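Everything rests on cutting ring C, the 4-hydroxy-2-pyranone, at C3–C4 and O1–C2. The feature exploited is its alternating oxygenation. O1, C6 (bearing the benzylic CH2), C5 and C4 map onto an acylketene, and C2 and C3 map onto a ketene acetal. In one operation, thermolysis of an arylacetyl Meldrum's acid with 1,1-diethoxyethene should form both bonds, close ring C and, after loss of ethanol, give its 2-ethoxy-4-pyranone form. The precursor already holds rings A and B joined through the ketone, the four phenols as methyl ethers, and the acyl Meldrum's acid on the ring B CH2. One BBr3 treatment then removes all five O-alkyl groups.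

Key step: step 7

Assumption: ring A is the propyl-bearing arene, ring B the arene bearing the CH2 link, and ring C the pyranone numbered O1, C2 (C=O), C3, C4 (C–OH), C5, C6 (C–CH2). The target has no stereocentre and is made as the 4-hydroxy-2-pyranone tautomer drawn.

Step 1
Reactants: 1 5-propylbenzene-1,3-diol
Product: 2 1,3-dimethoxy-5-propylbenzene
Conditions: MeI, K2CO3, acetone, reflux
Reagents that add atoms: iodomethane, SMILES CI
Why: Williamson ether synthesis, in which both phenoxides are methylated by SN2 on iodomethane and nothing else in the molecule reacts under these mild basic conditions.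

Step 2
Reactants: 2 1,3-dimethoxy-5-propylbenzene
Product: 4 2,4-dimethoxy-6-propylbenzaldehyde, via aryl iminium chloride 3 (not isolated)
Conditions: POCl3, DMF, 0 → 80 °C; then H2O
Reagents that add atoms: N,N-dimethylformamide, SMILES CN(C)C=O; water, SMILES O
Why: Vilsmeier–Haack formylation, in which the chloroiminium ion attacks C4 (equivalent to C6), para to one methoxy group and ortho to the other, as is usual for 5-alkylresorcinol dimethyl ethers, and water then hydrolyses iminium salt 3 to the aldehyde.

Step 3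
Reactants: 4 2,4-dimethoxy-6-propylbenzaldehyde
Product: 5 2,4-dimethoxy-6-propylbenzoic acid
Conditions: NaClO2, NaH2PO4, 2-methyl-2-butene, t-BuOH–H2O, rt
Reagents that add atoms: sodium chlorite, SMILES [Na+].[O-]Cl=O
Why: Pinnick oxidation, in which chlorous acid adds to the aldehyde and fragments to the acid while the alkene scavenger removes HOCl before it can chlorinate the electron-rich ring.

Step 4
Reactants: 5 2,4-dimethoxy-6-propylbenzoic acid; 6 methyl 2-(3,5-dimethoxyphenyl)acetate
Product: 8 methyl 2-[2-(2,4-dimethoxy-6-propylbenzoyl)-3,5-dimethoxyphenyl]acetate, via mixed trifluoroacetic anhydride 7 (not isolated)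
Conditions: (CF3CO)2O, CH2Cl2, 0 °C → rt (5 activated first, then 6 added)
Reagents that add atoms: none
Why: Friedel–Crafts acylation through mixed anhydride 7, whose two ortho substituents and two methoxy donors favour ionisation to the acylium ion; this attacks ring B at C2 (equivalent to C6), para to one methoxy group and ortho to the other, as is known for 3,5-dimethoxyphenylacetates and for anhydride-mediated syntheses of tetra-ortho-substituted benzophenones, and the absence of a strong Lewis acid keeps the ortho methyl ethers intact.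

Step 5
Reactants: 8 methyl 2-[2-(2,4-dimethoxy-6-propylbenzoyl)-3,5-dimethoxyphenyl]acetate
Product: 9 2-[2-(2,4-dimethoxy-6-propylbenzoyl)-3,5-dimethoxyphenyl]acetic acid
Conditions: LiOH, THF–H2O, rt; then 1 M HCl
Reagents that add atoms: lithium hydroxide, SMILES [Li+].[OH-]
Why: Saponification of the unhindered aliphatic methyl ester, to which the shielded diaryl ketone and the aryl ethers are inert at room temperature.

Step 6
Reactants: 9 2-[2-(2,4-dimethoxy-6-propylbenzoyl)-3,5-dimethoxyphenyl]acetic acid; 10 2,2-dimethyl-1,3-dioxane-4,6-dione (Meldrum's acid)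
Product: 11 5-{2-[2-(2,4-dimethoxy-6-propylbenzoyl)-3,5-dimethoxyphenyl]-1-hydroxyethylidene}-2,2-dimethyl-1,3-dioxane-4,6-dione
Conditions: DCC, DMAP, CH2Cl2, 0 °C → rt; then wash with 1 M HCl
Reagents that add atoms: none
Why: Standard carbodiimide/DMAP C-acylation of Meldrum's acid, in which the acylpyridinium ion is taken up by the Meldrum's acid anion and the product rests as its stabilised enolate until the acid wash, while any enol lactone formed by participation of the neighbouring ketone would itself acylate the same anion.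

Step 7
Reactants: 11 5-{2-[2-(2,4-dimethoxy-6-propylbenzoyl)-3,5-dimethoxyphenyl]-1-hydroxyethylidene}-2,2-dimethyl-1,3-dioxane-4,6-dione; 12 1,1-diethoxyethene
Product: 15 2-{[2-(2,4-dimethoxy-6-propylbenzoyl)-3,5-dimethoxyphenyl]methyl}-6-ethoxy-4H-pyran-4-one, via acylketene 13 (not isolated), via diethoxydihydropyranone cycloadduct 14 (not isolated)
Conditions: 12 (5 equiv), PhMe, 110 °C, slow addition of 11 in PhMe, acetone and EtOH distilled off
Reagents that add atoms: none
Why: Near 110 °C enol 11 fragments with loss of acetone and CO2 to acylketene 13, whose O=C–CH=C unit is an electron-poor oxadiene. The nucleophilic CH2 of ketene acetal 12 adds to the ketene carbon (new C3–C4 bond) and the enolate oxygen so formed closes on the diethoxycarbenium carbon (new O1–C2 bond), so ring C forms as a six-membered ring by a polar, stepwise inverse-demand hetero-Diels–Alder (4+2) cycloaddition that gives 14. Loss of ethanol across C2–C3 of 14, driven by the acidity of the C3 protons next to the C4 ketone and by the conjugation gained, then gives 2-ethoxy-4-pyranone 15, and no stereocentre is created. The closest known reaction type is the trapping of thermally generated acylketenes with enol ethers and ketene acetals to make 4-pyranones. Regiochemistry is fixed by the matched polarity of the two partners, while chemoselectivity against acylketene dimerisation, capture by the released ethanol and C-acylation of the free ortho CH of ring B is secured by the high nucleophilicity and excess of 12, the slow addition of 11 and the distillative removal of ethanol. The diaryl ketone, screened by four ortho substituents, could add to the acylketene only by forming a bridgehead alkene and should remain a spectator.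

Step 8
Reactants: 15 2-{[2-(2,4-dimethoxy-6-propylbenzoyl)-3,5-dimethoxyphenyl]methyl}-6-ethoxy-4H-pyran-4-one
Product: 16 6-{[2-(2,4-dihydroxy-6-propylbenzoyl)-3,5-dihydroxyphenyl]methyl}-4-hydroxy-2H-pyran-2-one
Conditions: BBr3 (10 equiv), CH2Cl2, −78 °C → rt; then H2O, 0 °C
Reagents that add atoms: none
Why: Lewis-acid ether cleavage, in which BBr3 binds the C4 carbonyl of ring C and the aryl ether oxygens, bromide removes the ethyl group from the pyrylium-like 2-ethoxy complex and the four aryl methyl groups by SN2, and aqueous work-up frees the four phenols and the 4-hydroxy-2-pyranone, a ring that tolerates this reagent.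

Compound list
1 | 5-propylbenzene-1,3-diol | CCCc1cc(O)cc(O)c1 | starting material
2 | 1,3-dimethoxy-5-propylbenzene | CCCc1cc(OC)cc(OC)c1 | intermediate
3 | [(2,4-dimethoxy-6-propylphenyl)methylidene]dimethylammonium chloride | CCCc1cc(OC)cc(OC)c1C=[N+](C)C.[Cl-] | intermediate
4 | 2,4-dimethoxy-6-propylbenzaldehyde | CCCc1cc(OC)cc(OC)c1C=O | intermediate
5 | 2,4-dimethoxy-6-propylbenzoic acid | CCCc1cc(OC)cc(OC)c1C(=O)O | intermediate
6 | methyl 2-(3,5-dimethoxyphenyl)acetate | COC(=O)Cc1cc(OC)cc(OC)c1 | starting material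
7 | 2,4-dimethoxy-6-propylbenzoic trifluoroacetic anhydride | CCCc1cc(OC)cc(OC)c1C(=O)OC(=O)C(F)(F)F | intermediate
8 | methyl 2-[2-(2,4-dimethoxy-6-propylbenzoyl)-3,5-dimethoxyphenyl]acetate | CCCc1cc(OC)cc(OC)c1C(=O)c1c(OC)cc(OC)cc1CC(=O)OC | intermediate
9 | 2-[2-(2,4-dimethoxy-6-propylbenzoyl)-3,5-dimethoxyphenyl]acetic acid | CCCc1cc(OC)cc(OC)c1C(=O)c1c(OC)cc(OC)cc1CC(=O)O | intermediate
10 | 2,2-dimethyl-1,3-dioxane-4,6-dione (Meldrum's acid) | CC1(C)OC(=O)CC(=O)O1 | starting material
11 | 5-{2-[2-(2,4-dimethoxy-6-propylbenzoyl)-3,5-dimethoxyphenyl]-1-hydroxyethylidene}-2,2-dimethyl-1,3-dioxane-4,6-dione | CCCc1cc(OC)cc(OC)c1C(=O)c1c(OC)cc(OC)cc1CC(O)=C1C(=O)OC(C)(C)OC1=O | intermediate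
12 | 1,1-diethoxyethene | C=C(OCC)OCC | starting material
13 | 4-[2-(2,4-dimethoxy-6-propylbenzoyl)-3,5-dimethoxyphenyl]but-1-ene-1,3-dione (acylketene) | CCCc1cc(OC)cc(OC)c1C(=O)c1c(OC)cc(OC)cc1CC(=O)C=C=O | intermediate
14 | 6-{[2-(2,4-dimethoxy-6-propylbenzoyl)-3,5-dimethoxyphenyl]methyl}-2,2-diethoxy-2,3-dihydro-4H-pyran-4-one | CCOC1(OCC)CC(=O)C=C(Cc2cc(OC)cc(OC)c2C(=O)c2c(OC)cc(OC)cc2CCC)O1 | intermediate
15 | 2-{[2-(2,4-dimethoxy-6-propylbenzoyl)-3,5-dimethoxyphenyl]methyl}-6-ethoxy-4H-pyran-4-one | CCOc1cc(=O)cc(Cc2cc(OC)cc(OC)c2C(=O)c2c(OC)cc(OC)cc2CCC)o1 | intermediate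
16 | 6-{[2-(2,4-dihydroxy-6-propylbenzoyl)-3,5-dihydroxyphenyl]methyl}-4-hydroxy-2H-pyran-2-one (CNP0306954.0) | CCCc1cc(O)cc(O)c1C(=O)c1c(O)cc(O)cc1Cc1cc(O)cc(=O)o1 | target

Total step count: 8.
Longest linear sequence: 8 steps (1 → 2 → 4 → 5 → 8 → 9 → 11 → 15 → 16). Compounds 6, 10 and 12 are bought.

Steps most likely to fail

**Step 7.**
- The strongly acidic enol of 11 may protonate the acid-sensitive ketene acetal before fragmentation sets in.
- The acylketene may be lost to dimerisation or to capture by liberated ethanol.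
- Fallback (sets out from 9, comes back at 16): ring C is closed at oxygen instead of at carbon.
- Acid 9 is converted with 1,1'-carbonyldiimidazole in THF into the acyl imidazole F1.
- F1 acylates the terminal carbon of the lithium dienolate of commercial 2,2,6-trimethyl-4H-1,3-dioxin-4-one (LiN(SiMe3)2, THF, −78 °C, excess dienolate) to give the keto-dioxinone F2.
- Heating F2 in toluene releases acetone and an acylketene that is captured by its own enolised ketone. This gives the tetra-O-methyl 4-hydroxy-2-pyranone F3.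
- BBr3 as in step 8 then leads to 16.

**Step 4.**
- Attack of the crowded acylium ion on ring B may be sluggish.
- Acylation may compete at the position between the two methoxy groups.
- The arene may be trifluoroacetylated instead.
- Fallback (sets out from 4 and 6, comes back at 9): the aryl–carbon bond is made intramolecularly at the aldehyde oxidation level.
- Ester 6 is reduced (LiAlH4, THF) to 2-(3,5-dimethoxyphenyl)ethanol F4.
- An acid-catalysed oxa-Pictet–Spengler condensation of F4 with aldehyde 4 (TsOH, toluene, removal of water) should give the racemic 1-aryl-6,8-dimethoxyisochroman F5.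
- The tether forces bond formation at the ring B carbon next to the side chain.
- Jones oxidation (CrO3, H2SO4, acetone, 0 °C) attacks the doubly benzylic C1–H and then the released primary alcohol. It gives keto acid 9 directly and bypasses steps 3 to 5.

**Step 8.**
- Cleavage of the two methyl ethers para to the ketone may stall, because their oxygens are conjugated with the boron-bound carbonyl.
- The long exposure then needed may cause Lewis-acid-promoted condensation of ring C onto the ketone.
- Fallback (sets out from 9, comes back at 16): the harsh demethylation is moved ahead of ring C and the phenols are carried as benzyl ethers.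
- BBr3, with forcing if needed, converts the robust acid 9 into the tetrahydroxy keto acid F6.
- BnBr and K2CO3 in DMF give the tetrabenzyl ether benzyl ester F7.
- LiOH gives the tetrabenzyl keto acid F8.
- The conditions of step 6 give the tetrabenzyl acyl Meldrum's acid F9, and those of step 7 give the tetrabenzyl 2-ethoxy-4-pyranone F10.
- Dilute HCl in aqueous THF hydrolyses the enol ether to the tetrabenzyl 4-hydroxy-2-pyranone F11.
- Hydrogenolysis (H2, Pd/C, EtOAc, rt) gives 16.

Further compounds
F1 | step 7 | 2-[2-(2,4-dimethoxy-6-propylbenzoyl)-3,5-dimethoxyphenyl]-1-(1H-imidazol-1-yl)ethan-1-one | CCCc1cc(OC)cc(OC)c1C(=O)c1c(OC)cc(OC)cc1CC(=O)n1ccnc1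
F2 | step 7 | 6-{3-[2-(2,4-dimethoxy-6-propylbenzoyl)-3,5-dimethoxyphenyl]-2-oxopropyl}-2,2-dimethyl-4H-1,3-dioxin-4-one | CC1(C)OC(=O)C=C(CC(=O)Cc2cc(OC)cc(OC)c2C(=O)c2c(OC)cc(OC)cc2CCC)O1
F3 | step 7 | 6-{[2-(2,4-dimethoxy-6-propylbenzoyl)-3,5-dimethoxyphenyl]methyl}-4-hydroxy-2H-pyran-2-one | CCCc1cc(OC)cc(OC)c1C(=O)c1c(OC)cc(OC)cc1Cc1cc(O)cc(=O)o1
F4 | step 4 | 2-(3,5-dimethoxyphenyl)ethanol | OCCc1cc(OC)cc(OC)c1
F5 | step 4 | 1-(2,4-dimethoxy-6-propylphenyl)-6,8-dimethoxy-3,4-dihydro-1H-isochromene (racemic) | CCCc1cc(OC)cc(OC)c1C1OCCc2cc(OC)cc(OC)c21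
F6 | step 8 | 2-[2-(2,4-dihydroxy-6-propylbenzoyl)-3,5-dihydroxyphenyl]acetic acid | CCCc1cc(O)cc(O)c1C(=O)c1c(O)cc(O)cc1CC(=O)O
F7 | step 8 | benzyl 2-{2-[2,4-bis(benzyloxy)-6-propylbenzoyl]-3,5-bis(benzyloxy)phenyl}acetate | CCCc1cc(OCc2ccccc2)cc(OCc2ccccc2)c1C(=O)c1c(OCc2ccccc2)cc(OCc2ccccc2)cc1CC(=O)OCc1ccccc1
F8 | step 8 | 2-{2-[2,4-bis(benzyloxy)-6-propylbenzoyl]-3,5-bis(benzyloxy)phenyl}acetic acid | CCCc1cc(OCc2ccccc2)cc(OCc2ccccc2)c1C(=O)c1c(OCc2ccccc2)cc(OCc2ccccc2)cc1CC(=O)O
F9 | step 8 | 5-(2-{2-[2,4-bis(benzyloxy)-6-propylbenzoyl]-3,5-bis(benzyloxy)phenyl}-1-hydroxyethylidene)-2,2-dimethyl-1,3-dioxane-4,6-dione | CCCc1cc(OCc2ccccc2)cc(OCc2ccccc2)c1C(=O)c1c(OCc2ccccc2)cc(OCc2ccccc2)cc1CC(O)=C1C(=O)OC(C)(C)OC1=O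
F10 | step 8 | 2-({2-[2,4-bis(benzyloxy)-6-propylbenzoyl]-3,5-bis(benzyloxy)phenyl}methyl)-6-ethoxy-4H-pyran-4-one | CCOc1cc(=O)cc(Cc2cc(OCc3ccccc3)cc(OCc3ccccc3)c2C(=O)c2c(OCc3ccccc3)cc(OCc3ccccc3)cc2CCC)o1
F11 | step 8 | 6-({2-[2,4-bis(benzyloxy)-6-propylbenzoyl]-3,5-bis(benzyloxy)phenyl}methyl)-4-hydroxy-2H-pyran-2-one | CCCc1cc(OCc2ccccc2)cc(OCc2ccccc2)c1C(=O)c1c(OCc2ccccc2)cc(OCc2ccccc2)cc1Cc1cc(O)cc(=O)o1
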